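The time I had was 5.0 h at a fixed temperature, and the flasks birch, oak and ash differed in the G charged.

| flask | D | G | time |
|---|---|---|---|
| birch | 0.050 M | 0.00500 M | 5.0 h |
| oak | 0.050 M | 0.0100 M | 5.0 h |
| ash | 0.050 M | 0.0200 M | 5.0 h |

    D + E → 2 E (k1 = 0.0282 /M/s)
    D → E (k2 = 1.64 × 10⁻⁷ /s)
    2 D → D2 (k3 = 0.00188 /M/s)
    D + G → D.G (k4 = 0.132 /M/s)

- percentages count the D that a species holds: one D2 counts as two
- a step written with two of one species runs at k times the square of its concentration and takes two of it each time
- "hardly changes" means that all values lie within two and a half points (for a concentration: within two and a half percent of the largest)
- run time (birch): 5.0 h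

- amount of E at the end, in percent of the D charged for birch, oak, ash, in this order
- how that number moves from the first to the last of them (falls, then rises / rises, then falls / hardly changes / falls all the way / rises all the way)

The bench rule for a scavenger says that G takes its own amount of D first and the rest of the D goes to product. In birch, the half-life of D on G, with G held at its charge, was 0.29 h, short against the run, and reckoned the same way for ash it was 0.0729 h. So I applied the rule and got ceilings for E of 90.0% in birch, 80.0% in oak and 60.0% in ash.

But the rule assumes that E is there to take the rest, and the flasks start without E. In birch, the direct step from D to E has a half-life of 49 d, far longer than the run, so it gives a trace, and E must multiply itself from that trace. Meanwhile the pairing of D into D2 has a first half-life of 1.48 h from the charged c(D), within the run.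

The border of the rule follows from the two rate laws. The E step takes D at its constant times c(D) times c(E), and the pairing takes D at 2 times its constant times c(D) squared, so one c(D) cancels. The two steps take D equally fast when c(E)/c(D) reaches 2 × 0.00188 /M/s / 0.0282 /M/s = 0.133, the crossing ratio, a selectivity factor. Below it the pairing takes D faster than the E step does, and above it the reverse holds.

I could not put a time on that crossing by hand. So I committed to a row under the ceilings, falling from birch to ash, since the ceiling of ash stood below that of birch.

The forecast gave 34.1%, 29.5% and 17.7%, a row that falls all the way, on these grounds: “More G leaves less D, which both lowers the final E ceiling and slows the take-off”.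

E at the end stood at 34.0% in birch, 29.5% in oak and 17.7% in ash, a row that falls all the way. At that moment birch held 55.1% of the D charged in D2, more than the 34.0% in E. Against the crossing ratio of 0.133, c(E)/c(D) after 2.50 h was 0.346 in birch, past it, and 0.0753 in ash, still short of it.

The numbers of this flask come from no measurement; the rest is arithmetic.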